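## Retrosynthetic overview

1. Ester last: the C6 hydroxyl of the diol core is acylated with a protected 4-hydroxybenzoyl donor, and the phenol is freed at the end.
2. Five-membered ring, formed second: C3–C4 aldol addition in a cycloheptene 1,4-diketone. The C4 carbonyl takes the place of the C4 cation that the cyclase quenches with water; this step sets C4 and gives the trans ring fusion.
3. Seven-membered ring, formed first: tail-to-head cation cyclisation C10→C1 (the 1,7-closure of the farnesyl→daucyl pathway) from a protonated isoprenyl diene. The central olefin is an enol ether (a dihydrofuran tying O6 to C2), which enforces the seven-membered mode and relays C6 to C1.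
4. Acyclic C15 precursor from 2,3-dimethylfuran, isoprene and 2-methyl-1-nitropropane; C6 is the only reagent-controlled stereocentre (Brown isoprenylboration).

Assumption: atoms carry daucane numbers (C1 = ring-fusion C–CH3, C2 = ketone, C3 = CH2, C4 = C(OH)iPr, C5 = ring-fusion CH, C6 = CH–O, C7 = CH2, C8(CH3)=C9, C10 = CH2), and the facial sense of the Brown reagent is taken from its acetaldehyde → (R)-pent-4-en-2-ol precedent (the antipodal pinene gives the antipode).

## Route

Step 1
Reactants: 1 2,3-dimethylfuran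
Product: 3 (2E)-3-methyl-4-oxopent-2-enal, via Z-enal 2 (not isolated)
Conditions: mCPBA (1.05 equiv), CH2Cl2, 0 °C; then pyridine (0.1 equiv), rt
Reagents that add atoms: mCPBA, OOC(=O)c1cccc(Cl)c1
Why: Oxidative ring opening of a furan to the cis-4-oxo-enal (furan → cis-enedione reaction), followed by base-catalysed Z→E isomerisation so that the later γ-hydroxy enone cannot re-close to a furan; no stereocentre is formed.

Step 2
Reactants: 3 (2E)-3-methyl-4-oxopent-2-enal; 4 isoprene
Product: 6 (3E,5S)-5-hydroxy-3-methyl-7-methylidenenona-3,8-dien-2-one, via borinate ester 5 (not isolated)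
Conditions: 4, TMP/n-BuLi/KOtBu, THF, −78 → −45 °C; (−)-Ipc2BOMe, −78 °C; BF3·OEt2; then 3, −78 °C; HOCH2CH2NH2 work-up
Reagents that add atoms: none
Why: Brown asymmetric allylboration with B-isoprenyl-Ipc2B from (+)-α-pinene (chair Zimmerman–Traxler transition state, aldehyde far faster than ketone) sets C6 as S, as in the ipsdienol synthesis from 3-methylbut-2-enal; the non-oxidative work-up spares the enone.

Step 3
Reactants: 6 (3E,5S)-5-hydroxy-3-methyl-7-methylidenenona-3,8-dien-2-one; 7 2-methyl-1-nitropropane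
Product: 8 (5S)-5-hydroxy-3-methyl-4-(2-methyl-1-nitropropyl)-7-methylidenenon-8-en-2-one
Conditions: 7 (3 equiv), DBU (0.2 equiv), MeCN, 0 °C
Reagents that add atoms: none
Why: Nitro-Michael addition of the nitronate (an acyl-anion equivalent) to C5, the only acceptor carbon, brings in C4 with its isopropyl group; the new centres at C1, C5 and the nitro carbon are later planarised or equilibrated, so the diastereomer mixture is carried on.

Step 4
Reactants: 8 (5S)-5-hydroxy-3-methyl-4-(2-methyl-1-nitropropyl)-7-methylidenenon-8-en-2-one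
Product: 10 (5S)-5-hydroxy-3-methyl-4-(2-methylpropanoyl)-7-methylidenenon-8-en-2-one, via sodium nitronate 9 (not isolated)
Conditions: NaOMe (1.1 equiv), MeOH, 0 °C; then aq. TiCl3 (6 equiv), NH4OAc, pH 5–6, 0 °C → rt
Reagents that add atoms: water, O
Why: McMurry reductive Nef reaction converts the secondary nitro group into the C4 ketone under buffered conditions that leave the diene, the β-hydroxy ketone and the C6 centre untouched.

Step 5
Reactants: 10 (5S)-5-hydroxy-3-methyl-4-(2-methylpropanoyl)-7-methylidenenon-8-en-2-one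
Product: 15 1-[(1S,2S,7R)-7-acetyl-2-hydroxy-4,7-dimethylcyclohept-4-en-1-yl]-2-methylpropan-1-one, via dihydrofuran 11 (not isolated), via allyl cation 12 (not isolated), via bridged oxocarbenium ion 13 (not isolated), via C5 epimer 14 (not isolated)
Conditions: PPTS (5 mol %), 4 Å MS, CH2Cl2 (0.005 M), rt; then HNTf2 (10 mol %), HFIP/CH2Cl2 1:4, −40 → 0 °C; H2O/THF; DBU (0.3 equiv), rt
Reagents that add atoms: water, O
Why: Proposed new method: the C6 hydroxyl and C2 ketone first close to a 2,3-dihydrofuran (cyclodehydration of a γ-hydroxy ketone), protonation of the 2-substituted diene then gives the tertiary/primary allyl cation that a cyclase makes from the farnesyl tail, and its primary end C10 is captured by the enol-ether carbon C1 (the only nucleophilic olefin carbon, so the six-membered bisabolyl mode is excluded) through a 7-oxabicyclo[4.2.1] transition state that forces C1–C2 and C6–O cis (C1 = R from C6 = S), after which water opens the bridged oxocarbenium ion and DBU equilibrates the enolisable C5 to the all-trans isomer; the closest known reaction types are acid-catalysed hydroalkylation of 1,3-dienes by enols, enol-ether-terminated cation–olefin cyclisations and tail-to-head cyclisations of tethered allyl cation/alkoxide pairs.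

Step 6
Reactants: 15 1-[(1S,2S,7R)-7-acetyl-2-hydroxy-4,7-dimethylcyclohept-4-en-1-yl]-2-methylpropan-1-one
Product: 18 (3R,3aS,4S,8aR)-3,4-dihydroxy-6,8a-dimethyl-3-(propan-2-yl)-3,3a,4,5,8,8a-hexahydroazulen-1(2H)-one, via dilithium enolate 16 (not isolated), via dilithium aldolate 17 (not isolated)
Conditions: LiHMDS (2.5 equiv), THF, −78 → −30 °C; aq. NH4Cl, −78 °C
Reagents that add atoms: none
Why: Intramolecular aldol addition of the kinetic methyl-ketone enolate (C3) to the C4 ketone (1,4-diketone → 3-hydroxycyclopentanone) is stopped at the lithium aldolate; with C1 and C5 fixed the ring is trans-fused, and lithium bridging of O6 and the C4 carbonyl places the isopropyl group on the H5 side, giving the 4β-hydroxyl (4R).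

Step 7
Reactants: 18 (3R,3aS,4S,8aR)-3,4-dihydroxy-6,8a-dimethyl-3-(propan-2-yl)-3,3a,4,5,8,8a-hexahydroazulen-1(2H)-one; 19 4-acetoxybenzoyl chloride
Product: 20 (3R,3aS,4S,8aR)-3-hydroxy-6,8a-dimethyl-1-oxo-3-(propan-2-yl)-1,2,3,3a,4,5,8,8a-octahydroazulen-4-yl 4-(acetyloxy)benzoate
Conditions: 19 (1.3 equiv), pyridine, DMAP (0.1 equiv), CH2Cl2, 0 °C → rt
Reagents that add atoms: none
Why: DMAP-catalysed acylation is selective for the secondary C6 hydroxyl over the tertiary C4 hydroxyl (the ferutinin-type esterification) and touches no stereocentre.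

Step 8
Reactants: 20 (3R,3aS,4S,8aR)-3-hydroxy-6,8a-dimethyl-1-oxo-3-(propan-2-yl)-1,2,3,3a,4,5,8,8a-octahydroazulen-4-yl 4-(acetyloxy)benzoate
Product: 21 (3R,3aS,4S,8aR)-3-hydroxy-6,8a-dimethyl-1-oxo-3-(propan-2-yl)-1,2,3,3a,4,5,8,8a-octahydroazulen-4-yl 4-hydroxybenzoate
Conditions: NH4OAc (10 equiv), MeOH/H2O 4:1, rt
Reagents that add atoms: none
Why: Neutral transesterification cleaves the aryl acetate much faster than the aroyl ester and spares the acid- and base-sensitive tertiary β-hydroxy ketone.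

## Compound list

1 | 2,3-dimethylfuran | Cc1occc1C | starting material
2 | (2Z)-3-methyl-4-oxopent-2-enal | CC(=O)/C(C)=C\C=O | intermediate
3 | (2E)-3-methyl-4-oxopent-2-enal | CC(=O)/C(C)=C/C=O | intermediate
4 | isoprene (2-methylbuta-1,3-diene) | C=CC(C)=C | starting material
5 | (3E,5S)-3-methyl-7-methylidene-2-oxonona-3,8-dien-5-yl diisopinocampheylborinate | CC(=O)/C(C)=C/[C@H](CC(=C)C=C)OB([C@@H]1C[C@@H]2C[C@H]([C@H]1C)C2(C)C)[C@@H]1C[C@@H]2C[C@H]([C@H]1C)C2(C)C | intermediate
6 | (3E,5S)-5-hydroxy-3-methyl-7-methylidenenona-3,8-dien-2-one | CC(=O)/C(C)=C/[C@@H](O)CC(=C)C=C | intermediate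
7 | 2-methyl-1-nitropropane | CC(C)C[N+](=O)[O-] | starting material
8 | (5S)-5-hydroxy-3-methyl-4-(2-methyl-1-nitropropyl)-7-methylidenenon-8-en-2-one (diastereomer mixture at the three new centres) | CC(=O)C(C)C(C(C(C)C)[N+](=O)[O-])[C@@H](O)CC(=C)C=C | intermediate
9 | sodium nitronate of 8 | CC(=O)C(C)C(C(C(C)C)=[N+]([O-])[O-])[C@@H](O)CC(=C)C=C.[Na+] | intermediate
10 | (5S)-5-hydroxy-3-methyl-4-(2-methylpropanoyl)-7-methylidenenon-8-en-2-one (open form; in equilibrium with its five-membered hemiketal) | CC(=O)C(C)C(C(=O)C(C)C)[C@@H](O)CC(=C)C=C | intermediate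
11 | 1-[(2S)-4,5-dimethyl-2-(2-methylidenebut-3-en-1-yl)-2,3-dihydrofuran-3-yl]-2-methylpropan-1-one | CC1=C(C)C(C(=O)C(C)C)[C@H](CC(=C)C=C)O1 | intermediate
12 | allyl cation from 11 (triflimide salt) | CC1=C(C)C(C(=O)C(C)C)[C@H](C[C+](C)C=C)O1.FC(F)(F)S(=O)(=O)[N-]S(=O)(=O)C(F)(F)F | intermediate
13 | bridged oxocarbenium ion, 7-oxabicyclo[4.2.1]non-3-ene core (triflimide salt) | CC1=[O+][C@H]2CC(C)=CC[C@]1(C)[C@H]2C(=O)C(C)C.FC(F)(F)S(=O)(=O)[N-]S(=O)(=O)C(F)(F)F | intermediate
14 | 1-[(1R,2S,7R)-7-acetyl-2-hydroxy-4,7-dimethylcyclohept-4-en-1-yl]-2-methylpropan-1-one (C5 epimer of 15) | CC1=CC[C@@](C)(C(C)=O)[C@@H](C(=O)C(C)C)[C@@H](O)C1 | intermediate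
15 | 1-[(1S,2S,7R)-7-acetyl-2-hydroxy-4,7-dimethylcyclohept-4-en-1-yl]-2-methylpropan-1-one (open form; in equilibrium with its bridged hemiketal) | CC1=CC[C@@](C)(C(C)=O)[C@H](C(=O)C(C)C)[C@@H](O)C1 | intermediate
16 | dilithium alkoxide-enolate of 15 | CC1=CC[C@@](C)(C(=C)[O-])[C@H](C(=O)C(C)C)[C@@H]([O-])C1.[Li+].[Li+] | intermediate
17 | dilithium aldolate of 18 | CC1=CC[C@@]2(C)C(=O)C[C@@]([O-])(C(C)C)[C@@H]2[C@@H]([O-])C1.[Li+].[Li+] | intermediate
18 | (3R,3aS,4S,8aR)-3,4-dihydroxy-6,8a-dimethyl-3-(propan-2-yl)-3,3a,4,5,8,8a-hexahydroazulen-1(2H)-one | CC1=CC[C@@]2(C)C(=O)C[C@@](O)(C(C)C)[C@@H]2[C@@H](O)C1 | intermediate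
19 | 4-acetoxybenzoyl chloride | CC(=O)Oc1ccc(cc1)C(Cl)=O | starting material
20 | (3R,3aS,4S,8aR)-3-hydroxy-6,8a-dimethyl-1-oxo-3-(propan-2-yl)-1,2,3,3a,4,5,8,8a-octahydroazulen-4-yl 4-(acetyloxy)benzoate | CC1=CC[C@@]2(C)C(=O)C[C@@](O)(C(C)C)[C@@H]2[C@@H](OC(=O)c2ccc(OC(C)=O)cc2)C1 | intermediate
21 | (3R,3aS,4S,8aR)-3-hydroxy-6,8a-dimethyl-1-oxo-3-(propan-2-yl)-1,2,3,3a,4,5,8,8a-octahydroazulen-4-yl 4-hydroxybenzoate | CC1=CC[C@@]2(C)C(=O)C[C@@](O)(C(C)C)[C@@H]2[C@@H](OC(=O)c2ccc(O)cc2)C1 | target

## Step count and risks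

Total step count: 8. Longest linear sequence: 8 (from 2,3-dimethylfuran).

Steps most likely to fail:

Step 5 (cation cyclisation). The 1,4-diketone 10 can go to a Paal–Knorr furan under acid, O6 can β-eliminate from the dihydrofuran, and the C5 equilibration may not favour 15 cleanly. The fallback separates cation generation from Brønsted acid. It sets out from 10: PPTS and sieves give the dihydrofuran 11, which is isolated this time. One equivalent of HCl in Et2O at −78 °C adds 1,4 across the diene to give the allylic chloride 1-[(2S)-2-(4-chloro-2-methylbut-2-en-1-yl)-4,5-dimethyl-2,3-dihydrofuran-3-yl]-2-methylpropan-1-one F1. AgNTf2 with 2,6-di-tert-butylpyridine in CH2Cl2 at −78 °C ionises F1 under aprotic, buffered conditions to the allyl cation 12; E/Z relay runs through the tertiary chloride. After hydrolysis and C5 equilibration the route comes back at 15.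

Step 3 (nitro-Michael on a γ-hydroxy enone). DBU may isomerise 6 to the furan or to the 1,4-diketone, which would lose C6, faster than the hindered nitronate adds. The fallback changes the acyl-anion equivalent and works at −78 °C. It sets out from 6: TESCl and imidazole give (3E,5S)-3-methyl-7-methylidene-5-[(triethylsilyl)oxy]nona-3,8-dien-2-one F2. 2-Lithio-2-isopropyl-1,3-dithiane in THF/HMPA at −78 °C adds 1,4 to give (5S)-3-methyl-7-methylidene-4-[2-(propan-2-yl)-1,3-dithian-2-yl]-5-[(triethylsilyl)oxy]non-8-en-2-one F3. MeI/CaCO3 in aqueous MeCN and then HF·pyridine unmask the ketone and the alcohol, and the route comes back at 10 (steps 3 and 4 are replaced by three steps).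

Step 6 (aldol ring closure). The 5-(enolendo) closure may be slow, and the aldolate may revert or dehydrate to the cyclopentenone. The fallback is a Lewis-acid aldol. It sets out from 15: TMSOTf and Et3N in CH2Cl2 at −78 °C give 1-[(1S,2S,7R)-4,7-dimethyl-2-[(trimethylsilyl)oxy]-7-{1-[(trimethylsilyl)oxy]ethenyl}cyclohept-4-en-1-yl]-2-methylpropan-1-one F4. TiCl4 in CH2Cl2 at −78 °C effects the intramolecular Mukaiyama aldol addition to the C4 ketone, and citric acid/MeOH work-up removes the remaining silyl group; the route comes back at 18.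

## Further compounds

F1 | step 5 | 1-[(2S)-2-(4-chloro-2-methylbut-2-en-1-yl)-4,5-dimethyl-2,3-dihydrofuran-3-yl]-2-methylpropan-1-one | CC1=C(C)C(C(=O)C(C)C)[C@H](CC(C)=CCCl)O1
F2 | step 3 | (3E,5S)-3-methyl-7-methylidene-5-[(triethylsilyl)oxy]nona-3,8-dien-2-one | CC(=O)/C(C)=C/[C@@H](O[Si](CC)(CC)CC)CC(=C)C=C
F3 | step 3 | (5S)-3-methyl-7-methylidene-4-[2-(propan-2-yl)-1,3-dithian-2-yl]-5-[(triethylsilyl)oxy]non-8-en-2-one | CC(=O)C(C)C(C1(C(C)C)SCCCS1)[C@@H](O[Si](CC)(CC)CC)CC(=C)C=C
F4 | step 6 | 1-[(1S,2S,7R)-4,7-dimethyl-2-[(trimethylsilyl)oxy]-7-{1-[(trimethylsilyl)oxy]ethenyl}cyclohept-4-en-1-yl]-2-methylpropan-1-one | CC1=CC[C@@](C)(C(=C)O[Si](C)(C)C)[C@H](C(=O)C(C)C)[C@@H](O[Si](C)(C)C)C1
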